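**Fixed split.** I started from what stays put at a fixed temperature: the couplings of starting material with partner have the same two reactants, so they divide what couples in the ratio of their constants, however the dosing goes.

    starting material + partner → target (k1 = 0.10 /M/s, Ea1 = 45.0 kJ/mol)
    starting material + partner → isomer of the product (k2 = 0.24 /M/s, Ea2 = 43.0 kJ/mol)
    starting material + partner → second isomer (k3 = 0.065 /M/s, Ea3 = 58.0 kJ/mol)
    2 partner → homo dimer (k4 = 0.16 /M/s, Ea4 = 74.0 kJ/mol)
    starting material + protic impurity → quenched substrate (k5 = 0.32 /M/s, Ea5 = 65.0 kJ/mol)
    crystals ⇌ target, rate k6*(cs6 - [target]) while solid is left; crystals form when [target] > cs6 (cs6 = 0.062 M, k6 = 0.17 /s)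
    (constants at 60 °C)

| flask | starting material | partner | protic impurity | temperature | time | remark |
|---|---|---|---|---|---|---|
| Thursday's | 0.10 M (fed, over 2.0 s) | 0.100 M | 5.00 mM | 60 °C | 30 s | all else is in the flask from the start; the feed brings no volume worth counting |
| Saturday's | 0.10 M | 0.100 M | 5.00 mM |  | 30 s | everything together at the start at 30 °C, warmed to 60 °C at 20 s |
| Monday's | 0.10 M | 0.100 M (fed, over 20 s) | 5.00 mM | 60 °C | 30 s | all else is in the flask from the start; the feed brings no volume worth counting |
| Wednesday's | 0.10 M | 0.100 M (in portions, 3, over 20 s) | 5.00 mM | 60 °C | 30 s | first portion at the start, last at 20 s |
| Friday's | 0.10 M (fed, over 20 s) | 0.100 M | 5.00 mM | 60 °C | 30 s | all else is in the flask from the start; the feed brings no volume worth counting |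
| Sunday's | 0.10 M | 0.100 M (fed, over 20 s) | 5.00 mM |  | 30 s | the addition at 30 °C, then warmed to 60 °C; the feed brings no volume worth counting |

- what is said of target includes crystals
- a doubled species enters its step squared and goes two at a time
- crystals is a solid; its amount is given per volume of the solution
- at 60 °C the constants are as listed, elsewhere as the activation energies make them

* the flask with the highest amount of isomer of the product, in percent of the starting material charged ("all alike" if they lie within 1.5 percentage points) (Thursday's / Saturday's / Monday's / Wednesday's / Friday's / Sunday's / all alike)
* final isomer of the product, as a percentage of the starting material charged, in Thursday's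
* final isomer of the product, as a percentage of the starting material charged, in Saturday's
* final isomer of the product, as a percentage of the starting material charged, in Monday's
* final isomer of the product, as a percentage of the starting material charged, in Wednesday's
* final isomer of the product, as a percentage of the starting material charged, in Friday's
* final isomer of the product, as a percentage of the starting material charged, in Sunday's

**Carried share.** At 60 °C the coupling constants summed to 0.405 /M/s, and by the constants 59.3 % of what coupled became isomer of the product. I called this the isomer share, the selectivity for the isomer. My rule, at a fixed temperature, was that isomer equals this share times what remains of the charge once the starting material left and the quenched substrate are taken off.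

**Main step.** I built up Thursday's. Its feed ran 2.0 s, so starting material arrived on average half of that late, leaving 29.0 s of reaction. With coupling by itself and charges equal, the coupled part is the dose over one plus the dose, where the dose is the summed constant times charge times time, here 1.17. That gave 54.0 % coupled and 32.0 % isomer.

**Partner dimer.** Partner also goes to homo dimer, two at a turn, so with the two level it falls with a constant of 0.725 /M/s, faster than starting material. Letting starting material feel this thinner partner left 53.1 % of it, so 46.9 % coupled and the isomer came down to 27.8 %, a correction of 4.2 percentage points. I had set the two level in the partner's own loss, so this figure leaned high.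

**The rest.** At the start protic impurity drew starting material at 3.95 % of the coupling rate, and taking that start value off the whole run, as a rough step, gave 26.7 %. By this reckoning target came to about 0.0116 M, below its solubility of 0.062 M, so I counted no crystals. My reckoning stopped there, at Thursday's.

**The forecast.** It named Thursday's, with 26 % for Thursday's, 19.9 % for Saturday's, 23.1 % for Monday's, 22.6 % for Wednesday's, 18.8 % for Friday's and 17.5 % for Sunday's. Its grounds: “how long both partners are present together at high concentration”. For Thursday's my figure stood 0.70 points above its figure.

**The flasks.** They gave 25.9 % for Thursday's, 20.3 % for Saturday's, 23.1 % for Monday's, 22.9 % for Wednesday's, 18.8 % for Friday's and 18.0 % for Sunday's, so the answer was Thursday's. Thursday's led Monday's by 2.8 points, more than the margin of 1.5 points.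

**Same share.** In Thursday's, 53.9 % of the starting material stood unreacted and 2.39 % as quenched substrate, so the share gave 25.9 % against the 25.9 % found. The neighbour was Sunday's left until 2.0 min, with amounts and the temperature course held, so its addition ran at 30 °C and not at the temperature of the share. There 33.3 % of the starting material stood unreacted and 3.95 % as quenched substrate, so the share of 60 °C gave 37.2 %, and that flask held 37.6 % of isomer of the product.

The numbers of this flask were drawn at random within sensible limits; the run is a simulation.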